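**Plan**

1. Retrosynthesis: the C-19 acetate, the C-2/C-3 diol (from a Δ2 olefin), the C-17 methyl (from a C-8 enol triflate) and the C-6–C-7 bond (aldol condensation) are removed first. Ring A is then cut at C-2–C-3 and C-4–C-5, and finally C-9–C-10 is cut (Claisen rearrangement).
2. Forward: (R)-citronellic acid gives the side-chain allylic alcohol. A ketal Claisen rearrangement joins it to a protected 2-methylcyclohexane-1,4-dione, setting C-9 and C-10. The ketone is turned into a temporary cyclohex-3-enone ring (C-2, C-1, C-10, C-5, C-6, C-7′).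
3. Key event: an (E)-alkenyllithium (C-3, C-4, C-18, C-19) adds to the C-2 carbonyl (bond C-2–C-3). The 3-oxido-1,5-diene C-4=C-3–C-2(O⁻)–C-7′–C-6=C-5 then undergoes an anionic oxy-Cope shift (bond C-4–C-5), turning the temporary ring into ring A as its C-2 enolate, which is trapped as the enol triflate.
4. Ring B is closed by ozonolysis and intramolecular aldol condensation; then follow the Δ2 diol, the C-17 methyl, the acetate and deprotection.
5. Stereochemistry: C-13 comes from citronellic acid; C-9 and C-10 from a reagent-set carbinol through a chair Claisen transition state; C-4 from the E geometry of the alkenyl unit and C-5 from the suprafacial shift on the ring face fixed by C-10; C-2 and C-3 from OsO4 attack anti to the axial C-19 and C-20 groups.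
6. Enabling feature: C-10 is quaternary, so ring A has no diene disconnection. However, the C-1–C-10 unit can bridge an oxygen-bearing C-2 and an olefinic C-5 in one six-membered ring, which places the two-carbon unit C-3–C-4 exactly across a [3,3] array.

Key step: step 12

Remark: locants C-1 to C-20 are the labdane-type numbering of the target carbons (C-18 methyl and C-19 acetoxymethyl on C-4, C-20 methyl on C-10, C-17 methyl on C-8, C-16 methyl on C-13). C-7′ is the ring carbon of the temporary ring that is lost later. Compounds 1, 7 and 15 are taken as commercially available.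

**Step 1**
Reactants: 1 (R)-citronellic acid, (3R)-3,7-dimethyloct-6-enoic acid
Product: 2 tert-butyl (3R)-3,7-dimethyloct-6-enoate
Conditions: Boc2O, DMAP (cat.), t-BuOH, 30 °C
Reagents that add atoms: di-tert-butyl dicarbonate (CC(C)(C)OC(=O)OC(=O)OC(C)(C)C)
Why: Esterification through the mixed carbonic anhydride leaves the olefin and C-13 untouched and gives an ester that should survive the organolithium and alkoxide chemistry later.

**Step 2**
Reactants: 2 tert-butyl (3R)-3,7-dimethyloct-6-enoate
Product: 4 tert-butyl (3R)-3-methyl-6-oxohexanoate, via ozonide 3 (not isolated)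
Conditions: O3, CH2Cl2, −78 °C; then PPh3, −78 °C → rt
Reagents that add atoms: ozone ([O-][O+]=O)
Why: Ozonolysis with reductive work-up cleaves the only olefin to the aldehyde whose carbonyl carbon becomes C-9.

**Step 3**
Reactants: 4 tert-butyl (3R)-3-methyl-6-oxohexanoate
Product: 5 tert-butyl (3R,6E)-3,7-dimethyl-8-oxonon-6-enoate
Conditions: Ph3P=C(Me)C(O)Me, toluene, 90 °C
Reagents that add atoms: 3-(triphenylphosphoranylidene)butan-2-one (CC(=O)C(C)=P(c1ccccc1)(c1ccccc1)c1ccccc1)
Why: Wittig olefination with the stabilised, α-branched ylide should give the (E)-trisubstituted enone and brings in C-8 and the methyl that becomes C-7.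

**Step 4**
Reactants: 5 tert-butyl (3R,6E)-3,7-dimethyl-8-oxonon-6-enoate
Product: 6 tert-butyl (3R,6E,8S)-8-hydroxy-3,7-dimethylnon-6-enoate
Conditions: (R)-2-methyl-CBS-oxazaborolidine (cat.), catecholborane, toluene, −78 °C
Reagents that add atoms: none
Why: Corey–Bakshi–Shibata reduction, with the alkenyl group as the large substituent, should set the (S)-carbinol under catalyst control, independent of the remote C-13 centre.

**Step 5**
Reactants: 7 7-methyl-1,4-dioxaspiro[4.5]decan-8-one (racemic)
Product: 8 8,8-dimethoxy-7-methyl-1,4-dioxaspiro[4.5]decane (racemic)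
Conditions: HC(OMe)3, MeOH, p-toluenesulfonic acid (cat.), rt; NaHCO3 quench
Reagents that add atoms: trimethyl orthoformate (COC(OC)OC), methanol (CO)
Why: Acid-catalysed ketalisation with the orthoformate as water scavenger converts the ketone into the dimethyl ketal needed for alcohol exchange, while the dioxolane should stay in place.

**Step 6**
Reactants: 8 8,8-dimethoxy-7-methyl-1,4-dioxaspiro[4.5]decane (excess) and 6 tert-butyl (3R,6E,8S)-8-hydroxy-3,7-dimethylnon-6-enoate
Product: 11 tert-butyl (3R,7E)-3,7-dimethyl-6-(7-methyl-8-oxo-1,4-dioxaspiro[4.5]decan-7-yl)non-7-enoate with C-9 and C-10 as in the target, via mixed ketal 9 (not isolated), via allyl enol ether 10 (not isolated)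
Conditions: EtCO2H (cat.), xylene, 140 °C, MeOH distilled off
Reagents that add atoms: none
Why: Ketal Claisen rearrangement: alcohol exchange, loss of methanol to the more substituted enol ether and a chair [3,3] shift (carbinol methyl equatorial, E olefin, ring-fixed enol ether geometry) should transfer the carbinol configuration to C-9 and to the quaternary C-10, whose racemic configuration in 7 is erased in the enol ether.

**Step 7**
Reactants: 11 Claisen ketone
Product: 12 enol triflate of 11 (C-5 triflyloxy, C-5=C-6 olefin)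
Conditions: KN(SiMe3)2, THF, −78 °C; then PhNTf2, −78 → 0 °C
Reagents that add atoms: N-phenylbis(trifluoromethanesulfonimide) (O=S(=O)(N(c1ccccc1)S(=O)(=O)C(F)(F)F)C(F)(F)F)
Why: The ketone has only one enolisable α-position (C-6, since C-10 is quaternary), so enolate O-sulfonylation gives a single enol triflate.

**Step 8**
Reactants: 12 enol triflate
Product: 13 tert-butyl (3R,7E)-3,7-dimethyl-6-(7-methyl-1,4-dioxaspiro[4.5]dec-8-en-7-yl)non-7-enoate
Conditions: Pd(OAc)2 (cat.), PPh3, n-Bu3N, HCO2H, DMF, 60 °C
Reagents that add atoms: none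
Why: Palladium-catalysed formate reduction of the enol triflate gives the C-5=C-6 olefin regiospecifically without touching the trisubstituted olefin.

**Step 9**
Reactants: 13 olefinic ketal
Product: 14 tert-butyl (3R,7E)-3,7-dimethyl-6-(1-methyl-5-oxocyclohex-2-en-1-yl)non-7-enoate (the temporary cyclohex-3-enone)
Conditions: pyridinium p-toluenesulfonate (cat.), acetone/H2O, 40 °C
Reagents that add atoms: water (O)
Why: Mild acid hydrolysis of the dioxolane unveils the C-2 ketone under conditions chosen to avoid migration of the β,γ-olefin into conjugation and to keep the tert-butyl ester.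

**Step 10**
Reactants: 15 prop-2-yn-1-ol
Product: 17 (E)-3-iodo-2-methylprop-2-en-1-ol, via alkenylalane 16 (not isolated)
Conditions: AlMe3, Cp2ZrCl2, CH2Cl2, 0 °C → rt; then I2, THF, −30 °C
Reagents that add atoms: trimethylaluminium (C[Al](C)C), iodine (II)
Why: Negishi carboalumination adds methyl and aluminium syn across the alkyne with aluminium at the terminal carbon, and iodinolysis with retention gives the E iodide (iodine cis to methyl).

**Step 11**
Reactants: 17 (E)-3-iodo-2-methylprop-2-en-1-ol
Product: 18 (E)-tert-butyl[(3-iodo-2-methylprop-2-en-1-yl)oxy]dimethylsilane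
Conditions: t-BuMe2SiCl, imidazole, DMF, rt
Reagents that add atoms: tert-butyldimethylsilyl chloride (CC(C)(C)[Si](C)(C)Cl)
Why: Silylation of the primary alcohol gives an ether that is stable to t-BuLi, alkoxides and ozone, and its oxygen is trans to the later carbon–lithium bond, so silyl migration is not possible.

**Step 12**
Reactants: 18 (E)-alkenyl iodide and 14 temporary cyclohex-3-enone
Product: 22 ring-A enol triflate (cyclohexene with C-2 triflyloxy and C-2=C-3 olefin; C-4 carries methyl and CH2OSi(t-Bu)Me2; C-5 carries H and vinyl; C-10 carries methyl and the C-9 side-chain carbon; C-4, C-5, C-9, C-10 and C-13 as in the target), via alkenyllithium 19 (not isolated), via lithium alkoxide 20 (not isolated), via potassium enolate 21 (not isolated)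
Conditions: 18, t-BuLi (2 equiv), Et2O, −78 °C; 14 in THF, −78 °C; then KOt-Bu, 18-crown-6, THF, −78 → 50 °C; then PhNTf2, −78 → 0 °C
Reagents that add atoms: N-phenylbis(trifluoromethanesulfonimide) (O=S(=O)(N(c1ccccc1)S(=O)(=O)C(F)(F)F)C(F)(F)F)
Why: Iodine–lithium exchange gives the (E)-alkenyllithium with retention; it adds to the C-2 carbonyl anti to the pseudoaxial C-20 methyl (the branched C-9 substituent is pseudoequatorial), so the alkenyl group is cis to the C-9 substituent, and after lithium–potassium exchange the 3-oxido-1,5-diene C-4=C-3–C-2(O⁻)–C-7′–C-6=C-5 undergoes an anionic oxy-Cope [3,3]-sigmatropic shift that makes C-4–C-5, breaks C-2–C-7′ and gives the C-2 enolate, which is O-triflated in the same flask. The closest known reaction type is the tandem 1,2-addition/anionic oxy-Cope rearrangement of β,γ-unsaturated ketones. Ring A (C-1, C-2, C-3, C-4, C-5, C-10) is closed by the sigmatropic shift itself, through a boat-like six-membered transition state enforced by the C-1–C-10 bridge between C-2 and C-5; it is a ring transposition and not a nucleophilic closure, so no exo or endo mode applies. C-5 is set by suprafacial delivery of C-4 to the ring face that carries the alkenyl group (hence H-5 trans to the C-20 methyl, the later trans ring fusion); C-4 is set by the E geometry of the alkenyl unit (the methyl cis to C-2 ends cis to H-5, the silyloxymethyl group cis to C-20); the C-2 carbinol centre disappears in the enolate. The step needs 1,2-addition in preference to proton abstraction from the β,γ-enone (low temperature), the stated facial selectivity (secured by the conformational bias at C-10) and regiochemical integrity of the enolate (aprotic medium, immediate trapping with PhNTf2).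

**Step 13**
Reactants: 22 ring-A enol triflate
Product: 24 keto aldehyde (C-5 carries CHO = C-6; C-9 carries an acetyl group = C-8 and C-7), via bis-ozonide 23 (not isolated)
Conditions: O3, CH2Cl2, −78 °C (Sudan red end point); then PPh3, −78 °C → rt
Reagents that add atoms: ozone ([O-][O+]=O)
Why: Ozone should attack the vinyl and the trisubstituted olefin much faster than the electron-poor enol triflate, unveiling the C-6 aldehyde and the C-8 methyl ketone in one operation.

**Step 14**
Reactants: 24 keto aldehyde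
Product: 26 trans-fused bicyclic enone (C-8 ketone, C-6=C-7 olefin, C-2 enol triflate), via aldol 25 (not isolated)
Conditions: Bn2NH·CF3CO2H (cat.), benzene, 50 °C
Reagents that add atoms: none
Why: Amine-salt-catalysed intramolecular aldol condensation (the methyl of the ketone attacks the aldehyde) is the only six-membered closure available and forms ring B; the hindered tertiary hydrogens at C-5 and C-9 are not expected to enolise under these conditions.

**Step 15**
Reactants: 26 bicyclic enone enol triflate
Product: 27 bicyclic dienone (C-2=C-3 olefin, C-6=C-7–C-8=O enone)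
Conditions: Pd(OAc)2 (cat.), PPh3, n-Bu3N, HCO2H, DMF, 60 °C
Reagents that add atoms: none
Why: Palladium-catalysed formate reduction of the enol triflate gives the Δ2 olefin; enones are tolerated under these conditions.

**Step 16**
Reactants: 27 bicyclic dienone
Product: 28 2,3-cis-diol (C-2 hydroxyl equatorial, C-3 hydroxyl axial, both anti to C-19 and C-20)
Conditions: OsO4 (cat.), N-methylmorpholine N-oxide, acetone/H2O, rt
Reagents that add atoms: osmium tetroxide (O=[Os](=O)(=O)=O), N-methylmorpholine N-oxide (C[N+]1([O-])CCOCC1), water (O)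
Why: Catalytic dihydroxylation should take the isolated Δ2 olefin in preference to the electron-poor enone olefin and from the face anti to the axial C-19 and C-20 substituents, which sets C-2 and C-3.

**Step 17**
Reactants: 28 diol
Product: 29 2,3-O-isopropylidene acetal of 28
Conditions: Me2C(OMe)2, pyridinium p-toluenesulfonate (cat.), CH2Cl2, rt
Reagents that add atoms: 2,2-dimethoxypropane (COC(C)(C)OC)
Why: Acetonide formation on the cis-diol protects both hydroxyls for the enolate, organozinc and acetylation steps.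

**Step 18**
Reactants: 29 acetonide enone
Product: 31 C-8 enol triflate (C-7=C-8 olefin, C-6 methylene), via lithium enolate 30 (not isolated)
Conditions: LiBH(s-Bu)3, THF, −78 °C; then PhNTf2, −78 → 0 °C
Reagents that add atoms: N-phenylbis(trifluoromethanesulfonimide) (O=S(=O)(N(c1ccccc1)S(=O)(=O)C(F)(F)F)C(F)(F)F)
Why: Conjugate hydride reduction of the β-unsubstituted cyclohexenone gives the C-7/C-8 enolate regiospecifically, and trapping it as the triflate fixes the olefin position without touching C-9.

**Step 19**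
Reactants: 31 C-8 enol triflate
Product: 32 C-8 methyl olefin (C-7=C-8, C-17 methyl in place)
Conditions: MeZnCl, Pd(PPh3)4 (cat.), THF, 50 °C
Reagents that add atoms: methylzinc chloride (C[Zn]Cl)
Why: Negishi cross-coupling replaces the triflate by methyl with retention of the olefin position and tolerates the ester, acetal and silyl ether.

**Step 20**
Reactants: 32 silyl ether
Product: 33 C-19 primary alcohol
Conditions: Bu4NF, THF, rt → 45 °C
Reagents that add atoms: none
Why: Fluoride cleaves the silyl ether and leaves the acetonide and the tert-butyl ester intact.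

**Step 21**
Reactants: 33 C-19 alcohol
Product: 34 C-19 acetate
Conditions: Ac2O, pyridine, DMAP (cat.), CH2Cl2, rt
Reagents that add atoms: acetic anhydride (CC(=O)OC(C)=O)
Why: Acetylation of the only free hydroxyl installs the acetate.

**Step 22**
Reactants: 34 protected acetate
Product: 35 target, (3R)-5-[(1R,4aS,5R,6R,7S,8aS)-5-(acetoxymethyl)-6,7-dihydroxy-2,5,8a-trimethyl-1,4,4a,5,6,7,8,8a-octahydronaphthalen-1-yl]-3-methylpentanoic acid
Conditions: CF3CO2H/CH2Cl2/H2O, 0 °C → rt
Reagents that add atoms: none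
Why: Acidolysis removes the acetonide and the tert-butyl ester (alkyl–oxygen cleavage) while the primary acetate and the trisubstituted olefin should survive a short exposure; acyl migration to O-3 is geometrically disfavoured because C-19 and O-3 are anti.

**Compound list**

1 | (R)-citronellic acid, (3R)-3,7-dimethyloct-6-enoic acid | CC(C)=CCC[C@@H](C)CC(=O)O | starting material
2 | tert-butyl (3R)-3,7-dimethyloct-6-enoate | CC(C)=CCC[C@@H](C)CC(=O)OC(C)(C)C | intermediate
3 | ozonide of 2, tert-butyl (3R)-5-(5,5-dimethyl-1,2,4-trioxolan-3-yl)-3-methylpentanoate | CC1(C)OOC(CC[C@@H](C)CC(=O)OC(C)(C)C)O1 | intermediate (not isolated)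
4 | tert-butyl (3R)-3-methyl-6-oxohexanoate | O=CCC[C@@H](C)CC(=O)OC(C)(C)C | intermediate
5 | tert-butyl (3R,6E)-3,7-dimethyl-8-oxonon-6-enoate | CC(=O)/C(C)=C/CC[C@@H](C)CC(=O)OC(C)(C)C | intermediate
6 | tert-butyl (3R,6E,8S)-8-hydroxy-3,7-dimethylnon-6-enoate | C[C@H](O)/C(C)=C/CC[C@@H](C)CC(=O)OC(C)(C)C | intermediate
7 | 7-methyl-1,4-dioxaspiro[4.5]decan-8-one (racemic) | CC1CC2(CCC1=O)OCCO2 | starting material
8 | 8,8-dimethoxy-7-methyl-1,4-dioxaspiro[4.5]decane (racemic) | COC1(OC)CCC2(CC1C)OCCO2 | intermediate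
9 | mixed methyl allyl ketal from 8 and 6 | COC1(O[C@@H](C)/C(C)=C/CC[C@@H](C)CC(=O)OC(C)(C)C)CCC2(CC1C)OCCO2 | intermediate (not isolated)
10 | allyl enol ether, tert-butyl (3R,6E,8S)-3,7-dimethyl-8-[(7-methyl-1,4-dioxaspiro[4.5]dec-7-en-8-yl)oxy]non-6-enoate | CC1=C(O[C@@H](C)/C(C)=C/CC[C@@H](C)CC(=O)OC(C)(C)C)CCC2(C1)OCCO2 | intermediate (not isolated)
11 | Claisen ketone, tert-butyl (3R,7E)-3,7-dimethyl-6-(7-methyl-8-oxo-1,4-dioxaspiro[4.5]decan-7-yl)non-7-enoate, C-9 and C-10 as in the target | C/C=C(\C)[C@@H](CC[C@@H](C)CC(=O)OC(C)(C)C)[C@]1(C)CC2(CCC1=O)OCCO2 | intermediate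
12 | enol triflate of 11 (C-5 triflyloxy, C-5=C-6) | C/C=C(\C)[C@@H](CC[C@@H](C)CC(=O)OC(C)(C)C)[C@]1(C)CC2(CC=C1OS(=O)(=O)C(F)(F)F)OCCO2 | intermediate
13 | tert-butyl (3R,7E)-3,7-dimethyl-6-(7-methyl-1,4-dioxaspiro[4.5]dec-8-en-7-yl)non-7-enoate | C/C=C(\C)[C@@H](CC[C@@H](C)CC(=O)OC(C)(C)C)[C@]1(C)CC2(CC=C1)OCCO2 | intermediate
14 | temporary cyclohex-3-enone, tert-butyl (3R,7E)-3,7-dimethyl-6-(1-methyl-5-oxocyclohex-2-en-1-yl)non-7-enoate | C/C=C(\C)[C@@H](CC[C@@H](C)CC(=O)OC(C)(C)C)[C@]1(C)CC(=O)CC=C1 | intermediate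
15 | prop-2-yn-1-ol | C#CCO | starting material
16 | (E)-alkenylalane from carboalumination (aluminium cis to methyl, O-bound AlMe2) | C[Al](C)/C=C(\C)CO[Al](C)C | intermediate (not isolated)
17 | (E)-3-iodo-2-methylprop-2-en-1-ol | OC/C(C)=C/I | intermediate
18 | (E)-tert-butyl[(3-iodo-2-methylprop-2-en-1-yl)oxy]dimethylsilane | CC(C)(C)[Si](C)(C)OC/C(C)=C/I | intermediate
19 | (E)-alkenyllithium from 18 (lithium cis to methyl) | [Li]/C=C(\C)CO[Si](C)(C)C(C)(C)C | intermediate (not isolated)
20 | lithium tertiary alkoxide from 19 and 14 (alkenyl on C-2 cis to the C-9 substituent on C-10) | C/C=C(\C)[C@@H](CC[C@@H](C)CC(=O)OC(C)(C)C)[C@]1(C)C[C@]([O-])(/C=C(\C)CO[Si](C)(C)C(C)(C)C)CC=C1.[Li+] | intermediate (not isolated)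
21 | potassium C-2 enolate of ring A after the [3,3] shift | CC(C)(C)[Si](C)(C)OC[C@@]1(C)[C@@H](C=C)[C@](C)([C@H](CC[C@@H](C)CC(=O)OC(C)(C)C)/C(C)=C/C)CC([O-])=C1.[K+] | intermediate (not isolated)
22 | ring-A enol triflate (C-2 triflyloxy, C-2=C-3; C-5 vinyl; C-4, C-5, C-9, C-10, C-13 as in the target) | CC(C)(C)[Si](C)(C)OC[C@@]1(C)[C@@H](C=C)[C@](C)([C@H](CC[C@@H](C)CC(=O)OC(C)(C)C)/C(C)=C/C)CC(OS(=O)(=O)C(F)(F)F)=C1 | intermediate
23 | bis-ozonide of 22 (1,2,4-trioxolanes at the former vinyl and trisubstituted olefins) | CC(C)(C)[Si](C)(C)OC[C@@]1(C)[C@@H](C2OCOO2)[C@](C)([C@H](CC[C@@H](C)CC(=O)OC(C)(C)C)C2(C)OOC(C)O2)CC(OS(=O)(=O)C(F)(F)F)=C1 | intermediate (not isolated)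
24 | keto aldehyde (C-6 formyl on C-5, acetyl on C-9) | CC(C)(C)[Si](C)(C)OC[C@@]1(C)[C@@H](C=O)[C@](C)([C@H](CC[C@@H](C)CC(=O)OC(C)(C)C)C(C)=O)CC(OS(=O)(=O)C(F)(F)F)=C1 | intermediate
25 | aldol adduct (C-6 hydroxyl, C-8 ketone), ring B closed | CC(C)(C)[Si](C)(C)OC[C@@]1(C)[C@H]2C(O)CC(=O)[C@@H](CC[C@@H](C)CC(=O)OC(C)(C)C)[C@]2(C)CC(OS(=O)(=O)C(F)(F)F)=C1 | intermediate (not isolated)
26 | trans-fused bicyclic enone (C-8 ketone, C-6=C-7) with C-2 enol triflate | CC(C)(C)[Si](C)(C)OC[C@@]1(C)[C@H]2C=CC(=O)[C@@H](CC[C@@H](C)CC(=O)OC(C)(C)C)[C@]2(C)CC(OS(=O)(=O)C(F)(F)F)=C1 | intermediate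
27 | bicyclic dienone (C-2=C-3 olefin; C-6=C-7–C-8=O) | CC(C)(C)[Si](C)(C)OC[C@@]1(C)[C@H]2C=CC(=O)[C@@H](CC[C@@H](C)CC(=O)OC(C)(C)C)[C@]2(C)CC=C1 | intermediate
28 | 2,3-cis-diol of the bicyclic enone | CC(C)(C)[Si](C)(C)OC[C@@]1(C)[C@H]2C=CC(=O)[C@@H](CC[C@@H](C)CC(=O)OC(C)(C)C)[C@]2(C)C[C@H](O)[C@@H]1O | intermediate
29 | 2,3-O-isopropylidene acetal of 28 | CC(C)(C)[Si](C)(C)OC[C@@]1(C)[C@H]2C=CC(=O)[C@@H](CC[C@@H](C)CC(=O)OC(C)(C)C)[C@]2(C)C[C@@H]3OC(C)(C)O[C@H]13 | intermediate
30 | lithium C-7/C-8 enolate from conjugate reduction of 29 | CC(C)(C)[Si](C)(C)OC[C@@]1(C)[C@H]2CC=C([O-])[C@@H](CC[C@@H](C)CC(=O)OC(C)(C)C)[C@]2(C)C[C@@H]3OC(C)(C)O[C@H]13.[Li+] | intermediate (not isolated)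
31 | C-8 enol triflate (C-7=C-8) | CC(C)(C)[Si](C)(C)OC[C@@]1(C)[C@H]2CC=C(OS(=O)(=O)C(F)(F)F)[C@@H](CC[C@@H](C)CC(=O)OC(C)(C)C)[C@]2(C)C[C@@H]3OC(C)(C)O[C@H]13 | intermediate
32 | C-8 methyl olefin, fully protected (silyl ether, acetonide, tert-butyl ester) | CC(C)(C)[Si](C)(C)OC[C@@]1(C)[C@H]2CC=C(C)[C@@H](CC[C@@H](C)CC(=O)OC(C)(C)C)[C@]2(C)C[C@@H]3OC(C)(C)O[C@H]13 | intermediate
33 | C-19 primary alcohol (acetonide, tert-butyl ester) | OC[C@@]1(C)[C@H]2CC=C(C)[C@@H](CC[C@@H](C)CC(=O)OC(C)(C)C)[C@]2(C)C[C@@H]3OC(C)(C)O[C@H]13 | intermediate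
34 | C-19 acetate (acetonide, tert-butyl ester) | CC(=O)OC[C@@]1(C)[C@H]2CC=C(C)[C@@H](CC[C@@H](C)CC(=O)OC(C)(C)C)[C@]2(C)C[C@@H]3OC(C)(C)O[C@H]13 | intermediate
35 | target, (3R)-5-[(1R,4aS,5R,6R,7S,8aS)-5-(acetoxymethyl)-6,7-dihydroxy-2,5,8a-trimethyl-1,4,4a,5,6,7,8,8a-octahydronaphthalen-1-yl]-3-methylpentanoic acid | CC(=O)OC[C@@]1(C)[C@H]2CC=C(C)[C@@H](CC[C@@H](C)CC(=O)O)[C@]2(C)C[C@H](O)[C@@H]1O | target

**Step count and risks**

Total step count: 22. Longest linear sequence: 19 steps (steps 1–4, 6–9, 12–22).

Steps most likely to fail: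

Step 12. What may go wrong: the alkenyllithium abstracts a proton from the doubly activated C-7′ methylene instead of adding to the carbonyl; the boat-like shift is slow because three contiguous substituted centres are formed; or the enolate loses its regiochemical integrity before triflation. The fallback separates the events and sets out from 14 and 19. The alkenyllithium 19 is transmetallated with CeCl3 and the non-basic alkenylcerium reagent is added to 14 at −78 °C, which should give after work-up the tertiary alcohol F1. This alcohol is deprotonated with KH in the presence of 18-crown-6 in THF and warmed (two-stage anionic oxy-Cope rearrangement). The enolate is silylated with Me3SiCl to the trimethylsilyl enol ether F2, which can be purified. MeLi then regenerates the regio-defined lithium enolate and PhNTf2 returns the route at 22.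

Step 6. What may go wrong: enol ether formation toward the unsubstituted α-carbon, ionisation of the secondary allylic alcohol under the acidic conditions with loss of chirality transfer, or leakage through a boat transition state. The fallback sets out from 7 and fixes the regiochemistry beforehand. Ketone 7 is converted through its kinetic trimethylsilyl enol ether with Pd(OAc)2 (Saegusa oxidation) into the enone F3, whose carbonyl can enolise only toward the methyl-bearing carbon. Ketal exchange of this enone with 6 (HC(OMe)3, EtCO2H (cat.), heat) and Claisen rearrangement of the cross-conjugated dienol ether should give the α′-quaternary enone F4. Its tosylhydrazone F5 (from p-toluenesulfonyl hydrazide) is reduced with catecholborane and NaOAc, which moves the double bond into the C-5=C-6 position. The route is rejoined at 13, and steps 7 and 8 are not needed.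

Step 14. What may go wrong: epimerisation α to the methyl ketone (C-9) or α to the aldehyde (C-5) under the condensation conditions, or a stop at the aldol stage. The fallback sets out from 24 and closes the ring as a directed Mukaiyama aldol. The aldehyde is selectively converted into the dimethyl acetal F6 (HC(OMe)3, pyridinium p-toluenesulfonate, MeOH). LiN(i-Pr)2 and Me3SiCl at −78 °C give the kinetic silyl enol ether F7 on the methyl side of the ketone. Me3SiOTf (cat.) in CH2Cl2 at −78 °C closes ring B to the β-methoxy ketone F8, and DBU eliminates methanol to rejoin the route at 26.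

**Further compounds**

F1 | step 12 | tertiary alcohol from alkenylcerium addition to 14 (alkenyl cis to the C-9 substituent) | C/C=C(\C)[C@@H](CC[C@@H](C)CC(=O)OC(C)(C)C)[C@]1(C)C[C@](O)(/C=C(\C)CO[Si](C)(C)C(C)(C)C)CC=C1
F2 | step 12 | trimethylsilyl enol ether of ring A (C-2 silyloxy, C-2=C-3) | CC(C)(C)[Si](C)(C)OC[C@@]1(C)[C@@H](C=C)[C@](C)([C@H](CC[C@@H](C)CC(=O)OC(C)(C)C)/C(C)=C/C)CC(O[Si](C)(C)C)=C1
F3 | step 6 | 7-methyl-1,4-dioxaspiro[4.5]dec-9-en-8-one (racemic) | CC1CC2(C=CC1=O)OCCO2
F4 | step 6 | α′-quaternary enone, tert-butyl (3R,7E)-3,7-dimethyl-6-(7-methyl-8-oxo-1,4-dioxaspiro[4.5]dec-9-en-7-yl)non-7-enoate, C-9 and C-10 as in the target | C/C=C(\C)[C@@H](CC[C@@H](C)CC(=O)OC(C)(C)C)[C@]1(C)CC2(C=CC1=O)OCCO2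
F5 | step 6 | p-toluenesulfonylhydrazone of F4 | C/C=C(\C)[C@@H](CC[C@@H](C)CC(=O)OC(C)(C)C)[C@]1(C)CC2(C=CC1=NNS(=O)(=O)c1ccc(C)cc1)OCCO2
F6 | step 14 | dimethyl acetal of the C-6 aldehyde of 24 | CC(C)(C)[Si](C)(C)OC[C@@]1(C)[C@@H](C(OC)OC)[C@](C)([C@H](CC[C@@H](C)CC(=O)OC(C)(C)C)C(C)=O)CC(OS(=O)(=O)C(F)(F)F)=C1
F7 | step 14 | kinetic trimethylsilyl enol ether of the methyl ketone of F6 | CC(C)(C)[Si](C)(C)OC[C@@]1(C)[C@@H](C(OC)OC)[C@](C)([C@H](CC[C@@H](C)CC(=O)OC(C)(C)C)C(=C)O[Si](C)(C)C)CC(OS(=O)(=O)C(F)(F)F)=C1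
F8 | step 14 | β-methoxy ketone with ring B closed (C-6 methoxy, C-8 ketone) | CC(C)(C)[Si](C)(C)OC[C@@]1(C)[C@H]2C(OC)CC(=O)[C@@H](CC[C@@H](C)CC(=O)OC(C)(C)C)[C@]2(C)CC(OS(=O)(=O)C(F)(F)F)=C1
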